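The earlier runs and the new flask were computed for an exercise; noise was put on by code.

The constants are hidden, so we read what we can from the delta run, which holds twice this flask's partner.

| flask | starting material | partner | precatalyst | remark | time |
|---|---|---|---|---|---|
| delta | 0.011 M (fed, over 4.0 min) | 0.023 M | 46 µM | run made earlier; the fed solution adds 0.25 times the starting volume |  |
| flask | 0.011 M (fed, over 4.0 min) | 0.0115 M | 46 µM | the fed solution adds 0.25 times the starting volume | 80 min |

- delta (time / min: product / %, starting material / %): 1.00: 0, 25.3; 3.00: 5.3, 69.7; 6.00: 17.3, 80.4; 8.00: 26.2, 72.5; 12.0: 39.7, 59.3; 15.0: 47.4, 52.4

(standard deviation of a reading: 1 percentage point)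

- every charge counts on the volume at the start, and the solution that is fed holds the whole dose
- the numbers in the tables scatter by 1 percentage point (one standard deviation)
- what may be going on: partner + catalyst intermediate A -> catalyst intermediate B; catalyst intermediate B -> catalyst intermediate C; starting material + free catalyst <-> catalyst intermediate A; catalyst intermediate C <-> free catalyst + product; partner -> decomposed reagent; partner + precatalyst -> free catalyst + spent reagent
- the reaction counts as stopped when no species that holds the starting material changes by six tenths of a point or more over the second half of the time
- percentages count the whole charge, also what has not yet gone in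

- the state of affairs at 80 min: stopped, and by what, or still going (the partner has run out first / forward and back rates have come level / it is still moving / no working catalyst is left / all of the starting material has reacted)
- amount of product at 80 min, in percent of the starting material charged

We count lifetimes of the starting material, taking minus the logarithm of the unconverted fraction of the charge. By 15.0 min the delta run has spent 0.642. Its pace was 0.0569 min⁻¹ between 6.00 min and 8.00 min, but 0.0455 min⁻¹ between 12.0 min and 15.0 min, slower. As a reading, that pace decays by 0.0343 min⁻¹, so 1.33 lifetimes are still to come, a rough figure given the scatter. Adding them gives 1.97, the lifetime count Θ: the total lifetimes a flask's partner buys.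

The proposed steps use partner in coupling, in freeing catalyst from precatalyst and in its own decomposition. We assume that the decay read above runs on a clock of its own, whatever the charge, and that coupling and freeing catalyst each bring one power of partner, so we take Θ to go with the square of the partner charge. This flask then gets a quarter of the delta count, 0.492 lifetimes, or 38.9% product. With the same decay, 0.0931 lifetimes fall between 40.0 min and 80 min, so we expect it still moving. One number is not enough: a first power instead gives 62.6%.

The forecast gives 56% and it is still moving: “Partner would finally run out near 55% product”.

The flask gives 38.0% at 80 min: the partner has run out first, with 0.0059% of its charge left, although it was charged at 1.05 equivalents of starting material.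

    partner + catalyst intermediate A → catalyst intermediate B (k = 264 L mol⁻¹ s⁻¹)
    catalyst intermediate B → catalyst intermediate C (k = 1.39 s⁻¹)
    starting material + free catalyst ⇌ catalyst intermediate A (K = 40.0 L mol⁻¹, k = 133 L mol⁻¹ s⁻¹)
    catalyst intermediate C ⇌ free catalyst + product (K = 0.0150 M, k = 1.29 s⁻¹)
    partner → decomposed reagent (k = 0.00103 s⁻¹)
    partner + precatalyst → free catalyst + spent reagent (k = 0.235 L mol⁻¹ s⁻¹)

Partner's decomposition has a half-life of 11 min, so 80 min spans 7.13 half-lives. At 6.47 min that reaction uses partner 1.6 times as fast as coupling does. In a second flask with 0.020 M partner, the squared count gives 1.49 lifetimes, but that flask spends 0.973, reaching 62.2% product.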